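The end share x_e, the target at the stop as a share of the starting material charged, is nearly constant in the readings: the dawn and midnight runs have different catalyst charges, yet their readings at 21 min differ by 0.00500 M, less than the scatter of 0.008 M. In the usual term, this end share marks the equilibrium position.

| flask | starting material | catalyst | time |
|---|---|---|---|
| dawn | 1.00 M | 0.0200 M |  |
| winter | 0.500 M | 0.0200 M |  |
| midnight | 1.00 M | 0.0600 M |  |
| summer | 1.00 M | 0.0200 M | 63 min |

- dawn run (time / min: [target] / M): 0.84: 0.011; 1.3: 0.040; 2.1: 0.068; 3.3: 0.146; 5.3: 0.249; 8.4: 0.362; 13: 0.442; 21: 0.515
- winter run (time / min: [target] / M): 0.84: 0.031; 1.3: 0.032; 2.1: 0.051; 3.3: 0.108; 5.3: 0.147; 8.4: 0.220; 13: 0.240; 21: 0.267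
- midnight run (time / min: [target] / M): 0.84: 0.037; 1.3: 0.108; 2.1: 0.210; 3.3: 0.345; 5.3: 0.450; 8.4: 0.493; 13: 0.526; 21: 0.510

(scatter of a reading: 0.008 M)

- Overall: starting material -> target, with catalyst as catalyst.
- Constant volume, constant temperature.
- Bound and free are read together.
- An order is taken over about fifteen percent of the charge, up and down.

1. order of the initial rate in [catalyst], near the charge of the dawn run, the rate being that where two percent of its starting material are target
2. order of the initial rate in [starting material], near the charge of the dawn run, the rate being that where two percent of its starting material are target (one fixed amount of target, the same in the runs compared)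
3. target in the summer run at 63 min, as a share of the starting material charged
4. which of these the readings show (the catalyst wakes slowly / the catalyst dies by itself / the product ties up the catalyst / a little impurity takes part of the catalyst at once / nothing beyond the main steps)

The midnight run read 0.526 M at 13 min and 0.510 M at 21 min. These differ by 0.0160 M, with a scatter of 0.008 M on each reading, so their mean over the charge is taken as x_e = 51.8%.

The summer flask holds 1.00 M starting material and 0.0200 M catalyst, the dawn charge. The dawn run had already reached 0.515 M at 21 min, and the summer flask is read later, at 63 min. By this reckoning it will then hold 0.518 M target. The catalyst is best left alone: the midnight run, with 3.00 times the dawn catalyst, read 0.510 M at 21 min, beside the 0.515 M of the dawn run.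

The forecast, which starts from “The plateau scales with the charge”, gives 52.5%, slightly above this x_e. It also gives orders of 0.61 in catalyst and 0.36 in starting material, and its choice is that the catalyst wakes slowly.

The summer run gives 52.2%, which is 0.40 percentage points from x_e, and the slowness of the conversion of catalyst into active catalyst makes no difference to the target in the summer run at 63 min. The orders are 0.64 in catalyst and 0.21 in starting material, so the forecast's order in starting material is 1.70 times too high, and the answer is that the catalyst wakes slowly.

    active catalyst + starting material ⇌ catalyst-substrate complex, settled at all times (2.470 L mol⁻¹)
    catalyst-substrate complex ⇌ target + active catalyst (4.854 min⁻¹, 10.74 L mol⁻¹ min⁻¹)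
    catalyst → active catalyst (0.9780 min⁻¹)

For the winter charge, x_e gives 0.259 M target, and the winter run read 0.267 M at 21 min.

Readings and results were generated by integration from invented constants; noise was put on by code.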